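**Plan**

Retrosynthesis (eudesmane numbering): the aryl–O bond of the C4 ether is cut first, then C4–C15, then the ring bonds C5–C10 and C6–C7 together, and last the chain bonds C8–C9, C4–C5 and C1–C10.
Forward: the open chain is joined in the order C1–C10 (carbocupration of propyne), C4–C5 (vinyl Grignard), C8–C9 (Suzuki coupling); rings A and B then arise together in one intramolecular Diels–Alder step; the C15 methyl and the magnolol unit follow.
Enabling feature: rings A and B are cis-fused, H5, the C10 methyl and the C7 side chain lie on one face, and the oxygenated C4 sits directly beside C5. This is the pattern a 1,7,9-decatrien-3-one delivers when diene carbon C10 carries the tether on its inward (Z) position and the methyl outward.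
Stereochemistry: C5/C7/C10 relative configuration comes from the diene geometry (Z at C9=C10, E at C7=C8) and the tether; absolute configuration from a chiral oxazaborolidinium catalyst; C4 from equatorial, β-face methyl addition to the conformationally locked cis-decalone, whose carbinol oxygen becomes the ether oxygen.

Key step: step 8

Remark on numbering: C4 is the oxygenated ring-A carbon, C5/C10 the ring fusion, C7 the carbon bearing the hydroxyisopropyl group (carbinol carbon C11), C15 the methyl on C4; β is the face of the C10 methyl.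
Remark on the catalyst: the α,α-diphenylprolinol-derived oxazaborolidinium ion is taken as whichever antipode exposes the C5 re face of the boron-bound vinyl ketone.

**Route**

Step 1
Reactants: 1 2-(3-chloropropyl)-1,3-dioxolane; 2 propyne
Product: 6 2-[(4Z)-5-iodo-4-methylpent-4-en-1-yl]-1,3-dioxolane, via Grignard reagent 3 (not isolated), via alkylcopper 4 (not isolated), via alkenylcopper 5 (not isolated)
Conditions: Mg, THF, reflux; CuBr·SMe2, Et2O/Me2S, −45 °C; propyne, −25 °C; I2, −50 → 0 °C
Reagents that add atoms: iodine, [I][I]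
Why: Normant carbocupration: the alkylcopper adds syn across propyne with the alkyl group on the internal carbon and copper on the terminal one, and iodinolysis of the alkenyl–copper bond with retention leaves iodine cis to the acetal chain (Z), the geometry that later puts the tether inward on C10.

Step 2
Reactants: 6 2-[(4Z)-5-iodo-4-methylpent-4-en-1-yl]-1,3-dioxolane
Product: 7 (5Z)-6-iodo-5-methylhex-5-enal
Conditions: 1 M HCl, THF, rt
Reagents that add atoms: water, O
Why: Acid-catalysed hydrolysis of the dioxolane to the aldehyde; the trisubstituted alkenyl iodide is inert to dilute aqueous acid, and the acetal is removed here, before the acid-labile dienylic silyl ether exists.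

Step 3
Reactants: 7 (5Z)-6-iodo-5-methylhex-5-enal; 8 vinylmagnesium bromide
Product: 9 (7Z)-8-iodo-7-methylocta-1,7-dien-3-ol (racemic at C3)
Conditions: THF, −78 °C; then H2O
Reagents that add atoms: none
Why: Grignard 1,2-addition of the vinyl nucleophile to the aldehyde at −78 °C, where the alkenyl iodide does not undergo halogen–magnesium exchange; the new carbinol centre is formed racemic and is erased by the oxidation in step 7.

Step 4
Reactants: 10 2-methylbut-3-yn-2-ol
Product: 11 triethyl[(2-methylbut-3-yn-2-yl)oxy]silane
Conditions: Et3SiOTf, 2,6-lutidine, CH2Cl2, 0 °C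
Reagents that add atoms: triethylsilyl trifluoromethanesulfonate, CC[Si](CC)(CC)OS(=O)(=O)C(F)(F)F
Why: Silylation of the tertiary propargylic alcohol with the silyl triflate and a hindered pyridine base, which masks the future C11 hydroxyl through the organometallic, Lewis-acid and arylation steps.

Step 5
Reactants: 11 triethyl[(2-methylbut-3-yn-2-yl)oxy]silane
Product: 12 triethyl{[(3E)-2-methyl-4-(4,4,5,5-tetramethyl-1,3,2-dioxaborolan-2-yl)but-3-en-2-yl]oxy}silane
Conditions: pinacolborane, Cp2Zr(H)Cl (5 mol %), Et3N (10 mol %), neat, 60 °C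
Reagents that add atoms: pinacolborane, CC1(C)OBOC1(C)C
Why: Zirconium-hydride-catalysed hydroboration of the terminal alkyne is a syn, anti-Markovnikov addition, so boron ends on the terminal carbon and the alkene is E.

Step 6
Reactants: 9 (7Z)-8-iodo-7-methylocta-1,7-dien-3-ol; 12 the E-alkenyl pinacol boronate
Product: 13 (7Z,9E)-7,11-dimethyl-11-[(triethylsilyl)oxy]dodeca-1,7,9-trien-3-ol (racemic at C3)
Conditions: Pd(PPh3)4 (5 mol %), aq. K3PO4, THF, 45 °C, degassed
Reagents that add atoms: none
Why: Suzuki–Miyaura cross-coupling forms C8–C9 with retention of configuration in both partners, so the Z geometry at C9=C10 and the E geometry at C7=C8 are carried into the diene, and the free secondary alcohol and the silyl ether tolerate the mild aqueous base.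

Step 7
Reactants: 13 (7Z,9E)-7,11-dimethyl-11-[(triethylsilyl)oxy]dodeca-1,7,9-trien-3-ol
Product: 14 (7Z,9E)-7,11-dimethyl-11-[(triethylsilyl)oxy]dodeca-1,7,9-trien-3-one
Conditions: Dess–Martin periodinane, NaHCO3, CH2Cl2, 0 °C; cold filtration, solution used at once
Reagents that add atoms: none
Why: Dess–Martin oxidation of the secondary allylic alcohol under buffered, non-acidic conditions at 0 °C gives the vinyl ketone without touching the diene or the silyl ether, and the cold solution is taken on directly so that no uncatalysed cycloaddition takes place on standing.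

Step 8
Reactants: 14 (7Z,9E)-7,11-dimethyl-11-[(triethylsilyl)oxy]dodeca-1,7,9-trien-3-one
Product: 15 (4aR,7S,8aS)-4a-methyl-7-{2-[(triethylsilyl)oxy]propan-2-yl}-3,4,4a,7,8,8a-hexahydronaphthalen-1(2H)-one (cis-fused; eudesmane numbering 5S,7S,10R; H5, C10 methyl and C7 side chain all β; C8=C9 alkene)
Conditions: 3,3-diphenyl-1-(2-methylphenyl)tetrahydro-1H,3H-pyrrolo[1,2-c][1,3,2]oxazaborole (20 mol %; catalyst antipode chosen to give 15) + HN(SO2CF3)2 (17 mol %), pre-mixed at −25 °C; CH2Cl2, −78 → −40 °C
Reagents that add atoms: none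
Why: Proposed new method: the N-protonated oxazaborolidine binds the C4 carbonyl oxygen syn to the vinyl group, lowers the enone LUMO and lets a concerted, asynchronous [4+2] addition of C5=C6 across the C10=C9–C8=C7 diene run at −78 to −40 °C, below the temperatures of the uncatalysed cyclisation and of the 1,5-hydrogen shift of the Z-diene; the reasoning joins two known reaction types that have not been combined, the oxazaborolidinium-catalysed intermolecular Diels–Alder reaction of vinyl ketones and acrylates and the thermal intramolecular Diels–Alder reaction of Z-diene 1,7,9-decatrien-3-ones to cis-fused octalones. Ring A closes as a six-membered ring in a type 1 (terminus-tethered) mode through the four-atom tether C1–C4 when the C5–C10 bond forms, with the tether carbonyl exo, and ring B is the new cyclohexene completed by the C6–C7 bond. Because the tether occupies the inward (Z) position on C10, only the cis-fused transition state can be reached, so the tether fixes H5 syn to the outward C10 methyl, and the E geometry of C7=C8 places the outward C7 side chain on the same face. The absolute configuration (5S,7S,10R) comes from the catalyst, whose prolinol aryl group covers one face of the s-trans enone so that the diene adds to the C5 re face. The step needs enantioface selectivity over the racemic background reaction and chemoselectivity over ionisation of the dienylic tertiary silyl ether; the low temperature, the single accessible ring-fusion geometry and a slight deficit of HN(SO2CF3)2 relative to the oxazaborolidine are what secure them.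

Step 9
Reactants: 15 the cis-fused octenone
Product: 16 (4aR,7R,8aS)-4a-methyl-7-{2-[(triethylsilyl)oxy]propan-2-yl}octahydronaphthalen-1(2H)-one (cis-fused; eudesmane numbering 5S,7R,10R)
Conditions: H2 (1 atm), 10 % Pd on carbon, EtOAc, rt
Reagents that add atoms: none
Why: Heterogeneous catalytic hydrogenation saturates the only alkene, the cis-disubstituted C8=C9 bond, creating no stereocentre; under neutral conditions in ethyl acetate the ketone, the C5 centre and the triethylsilyl ether are unaffected.

Step 10
Reactants: 16 the cis-fused decalone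
Product: 17 (1R,4aR,7R,8aS)-1,4a-dimethyl-7-{2-[(triethylsilyl)oxy]propan-2-yl}decahydronaphthalen-1-ol (eudesmane numbering: 4α-OH, 4β-CH3, 5β-H, 7β-side chain, 10β-CH3)
Conditions: MeMgBr, CeCl3 (anhydrous), THF, −78 → 0 °C; then H2O
Reagents that add atoms: methylmagnesium bromide, C[Mg]Br
Why: CeCl3-mediated Grignard 1,2-addition (Imamoto conditions) outruns enolisation toward C5; in the cis-decalone, held in the chair–chair form with the C7 side chain equatorial, the axial α approach to C4 is blocked by the syn-axial C10–C9 bond, so the methyl group enters equatorially from the β face and the hydroxyl ends axial and α, giving (4R).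

Step 11
Reactants: 18 magnolol (5,5'-diallylbiphenyl-2,2'-diol)
Product: 19 5,5'-diallyl-2'-[(triisopropylsilyl)oxy]biphenyl-2-ol
Conditions: i-Pr3SiCl (1 equiv), imidazole, DMF, 0 °C → rt
Reagents that add atoms: chlorotriisopropylsilane, CC(C)[Si](Cl)(C(C)C)C(C)C
Why: Monosilylation of the C2-symmetric biphenol: the first bulky triisopropylsilyl group shields the neighbouring hydroxyl, so the mono-ether is favoured and unreacted 18 can be recycled.

Step 12
Reactants: 19 5,5'-diallyl-2'-[(triisopropylsilyl)oxy]biphenyl-2-ol
Product: 20 5,5'-diallyl-2'-[(triisopropylsilyl)oxy]biphenyl-2-yl trifluoromethanesulfonate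
Conditions: Tf2O, pyridine, CH2Cl2, 0 °C
Reagents that add atoms: trifluoromethanesulfonic anhydride, O=S(=O)(OS(=O)(=O)C(F)(F)F)C(F)(F)F
Why: Sulfonylation of the remaining phenol with triflic anhydride and pyridine converts the C–O bond into a handle for palladium chemistry.

Step 13
Reactants: 20 the aryl triflate
Product: 21 tributyl{5,5'-diallyl-2'-[(triisopropylsilyl)oxy]biphenyl-2-yl}stannane
Conditions: (Bu3Sn)2, Pd(PPh3)4 (5 mol %), LiCl, 1,4-dioxane, 100 °C
Reagents that add atoms: hexabutylditin, CCCC[Sn](CCCC)(CCCC)[Sn](CCCC)(CCCC)CCCC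
Why: Palladium-catalysed stannylation of the aryl triflate with hexabutylditin (oxidative addition, tin transmetalation assisted by chloride, reductive elimination) places tin exactly on the former phenol carbon; allyl groups and the silyl ether are spectators.

Step 14
Reactants: 21 the arylstannane
Product: 22 {5,5'-diallyl-2'-[(triisopropylsilyl)oxy]biphenyl-2-yl}(4-methoxyphenyl)iodonium 4-methylbenzenesulfonate
Conditions: 4-MeOC6H4I(OAc)2, TsOH·H2O, MeCN/CH2Cl2, 0 °C → rt
Reagents that add atoms: 1-(diacetoxyiodo)-4-methoxybenzene, COc1ccc(I(OC(C)=O)OC(C)=O)cc1; p-toluenesulfonic acid monohydrate, Cc1ccc(S(=O)(=O)O)cc1.O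
Why: Ipso-destannylation by the Koser-type hydroxy(tosyloxy)iodoarene formed in the flask transfers the aryl group from tin to trivalent iodine regiospecifically, giving the unsymmetrical diaryliodonium tosylate under conditions mild enough for the allyl groups and the silyl ether.

Step 15
Reactants: 17 the 4α-carbinol; 22 the diaryliodonium tosylate
Product: 24 2-{[(1R,4aR,7R,8aS)-1,4a-dimethyl-7-{2-[(triethylsilyl)oxy]propan-2-yl}decahydronaphthalen-1-yl]oxy}-5,5'-diallyl-2'-[(triisopropylsilyl)oxy]biphenyl, via sodium alkoxide 23 (not isolated)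
Conditions: NaN(SiMe3)2, toluene/THF, 0 °C; then 22, rt → 40 °C
Reagents that add atoms: none
Why: Metal-free O-arylation by ligand coupling at trivalent iodine: the tertiary alkoxide binds iodine and couples with the ipso carbon of the ortho-substituted, less electron-rich biaryl group while the 4-methoxyphenyl group leaves as 4-iodoanisole, a reaction established for tertiary alkoxides and ortho-substituted diaryliodonium salts; the C4–O bond is not broken, so the C4 configuration is retained.

Step 16
Reactants: 24 the doubly silylated ether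
Product: 25 2-[(2R,4aR,8R,8aS)-8-{[2'-hydroxy-5,5'-di(prop-2-en-1-yl)biphenyl-2-yl]oxy}-4a,8-dimethyldecahydronaphthalen-2-yl]propan-2-ol (target; eudesmane numbering 4R,5S,7R,10R)
Conditions: Bu4NF, THF, rt → 45 °C
Reagents that add atoms: none
Why: Fluoride cleaves both Si–O bonds, the aryl triisopropylsilyl ether fast and the tertiary triethylsilyl ether on gentle warming, and leaves the tertiary alkyl aryl ether, the allyl groups and all four stereocentres untouched.

**Compound list**

1 | 2-(3-chloropropyl)-1,3-dioxolane | ClCCCC1OCCO1 | starting material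
2 | propyne | CC#C | starting material
3 | [3-(1,3-dioxolan-2-yl)propyl]magnesium chloride | Cl[Mg]CCCC1OCCO1 | intermediate
4 | [3-(1,3-dioxolan-2-yl)propyl]copper (MgBrCl/SMe2 complex) | [Cu]CCCC1OCCO1 | intermediate
5 | [(1Z)-5-(1,3-dioxolan-2-yl)-2-methylpent-1-en-1-yl]copper | [Cu]\C=C(C)/CCCC1OCCO1 | intermediate
6 | 2-[(4Z)-5-iodo-4-methylpent-4-en-1-yl]-1,3-dioxolane | I\C=C(C)/CCCC1OCCO1 | intermediate
7 | (5Z)-6-iodo-5-methylhex-5-enal | O=CCCC/C(C)=C\I | intermediate
8 | vinylmagnesium bromide | C=C[Mg]Br | starting material
9 | (7Z)-8-iodo-7-methylocta-1,7-dien-3-ol (racemic) | C=CC(O)CCC/C(C)=C\I | intermediate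
10 | 2-methylbut-3-yn-2-ol | CC(C)(O)C#C | starting material
11 | triethyl[(2-methylbut-3-yn-2-yl)oxy]silane | C#CC(C)(C)O[Si](CC)(CC)CC | intermediate
12 | triethyl{[(3E)-2-methyl-4-(4,4,5,5-tetramethyl-1,3,2-dioxaborolan-2-yl)but-3-en-2-yl]oxy}silane | CC1(C)OB(/C=C/C(C)(C)O[Si](CC)(CC)CC)OC1(C)C | intermediate
13 | (7Z,9E)-7,11-dimethyl-11-[(triethylsilyl)oxy]dodeca-1,7,9-trien-3-ol (racemic at C3) | C=CC(O)CCC/C(C)=C\C=C\C(C)(C)O[Si](CC)(CC)CC | intermediate
14 | (7Z,9E)-7,11-dimethyl-11-[(triethylsilyl)oxy]dodeca-1,7,9-trien-3-one | C=CC(=O)CCC/C(C)=C\C=C\C(C)(C)O[Si](CC)(CC)CC | intermediate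
15 | (4aR,7S,8aS)-4a-methyl-7-{2-[(triethylsilyl)oxy]propan-2-yl}-3,4,4a,7,8,8a-hexahydronaphthalen-1(2H)-one | O=C1CCC[C@]2(C)C=C[C@@H](C(C)(C)O[Si](CC)(CC)CC)C[C@@H]21 | intermediate
16 | (4aR,7R,8aS)-4a-methyl-7-{2-[(triethylsilyl)oxy]propan-2-yl}octahydronaphthalen-1(2H)-one | O=C1CCC[C@]2(C)CC[C@@H](C(C)(C)O[Si](CC)(CC)CC)C[C@@H]21 | intermediate
17 | (1R,4aR,7R,8aS)-1,4a-dimethyl-7-{2-[(triethylsilyl)oxy]propan-2-yl}decahydronaphthalen-1-ol | O[C@]1(C)CCC[C@]2(C)CC[C@@H](C(C)(C)O[Si](CC)(CC)CC)C[C@@H]21 | intermediate
18 | magnolol (5,5'-diallylbiphenyl-2,2'-diol) | C=CCc1ccc(O)c(-c2cc(CC=C)ccc2O)c1 | starting material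
19 | 5,5'-diallyl-2'-[(triisopropylsilyl)oxy]biphenyl-2-ol | C=CCc1ccc(O)c(-c2cc(CC=C)ccc2O[Si](C(C)C)(C(C)C)C(C)C)c1 | intermediate
20 | 5,5'-diallyl-2'-[(triisopropylsilyl)oxy]biphenyl-2-yl trifluoromethanesulfonate | C=CCc1ccc(OS(=O)(=O)C(F)(F)F)c(-c2cc(CC=C)ccc2O[Si](C(C)C)(C(C)C)C(C)C)c1 | intermediate
21 | tributyl{5,5'-diallyl-2'-[(triisopropylsilyl)oxy]biphenyl-2-yl}stannane | C=CCc1ccc([Sn](CCCC)(CCCC)CCCC)c(-c2cc(CC=C)ccc2O[Si](C(C)C)(C(C)C)C(C)C)c1 | intermediate
22 | {5,5'-diallyl-2'-[(triisopropylsilyl)oxy]biphenyl-2-yl}(4-methoxyphenyl)iodonium 4-methylbenzenesulfonate | C=CCc1ccc([I+]c2ccc(OC)cc2)c(-c2cc(CC=C)ccc2O[Si](C(C)C)(C(C)C)C(C)C)c1.Cc1ccc(S(=O)(=O)[O-])cc1 | intermediate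
23 | sodium (1R,4aR,7R,8aS)-1,4a-dimethyl-7-{2-[(triethylsilyl)oxy]propan-2-yl}decahydronaphthalen-1-olate | [Na+].[O-][C@]1(C)CCC[C@]2(C)CC[C@@H](C(C)(C)O[Si](CC)(CC)CC)C[C@@H]21 | intermediate
24 | 2-{[(1R,4aR,7R,8aS)-1,4a-dimethyl-7-{2-[(triethylsilyl)oxy]propan-2-yl}decahydronaphthalen-1-yl]oxy}-5,5'-diallyl-2'-[(triisopropylsilyl)oxy]biphenyl | C=CCc1ccc(O[Si](C(C)C)(C(C)C)C(C)C)c(-c2cc(CC=C)ccc2O[C@]2(C)CCC[C@]3(C)CC[C@@H](C(C)(C)O[Si](CC)(CC)CC)C[C@@H]32)c1 | intermediate
25 | 2-[(2R,4aR,8R,8aS)-8-{[2'-hydroxy-5,5'-di(prop-2-en-1-yl)biphenyl-2-yl]oxy}-4a,8-dimethyldecahydronaphthalen-2-yl]propan-2-ol | C=CCc1ccc(O)c(-c2cc(CC=C)ccc2O[C@]2(C)CCC[C@]3(C)CC[C@@H](C(C)(C)O)C[C@@H]32)c1 | target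

**Step count**

Total step count: 16. Longest linear sequence: 10 steps (1, 2, 3, 6, 7, 8, 9, 10, 15, 16); steps 4–5 and 11–14 are side branches.

**Steps most likely to fail**

Step 8. The enantioface discrimination may be eroded because the uncatalysed cyclisation competes, or because the cis-only, carbonyl-exo transition state, which holds the C8–C9 unit over H5 and not over the bound carbonyl, fits the chiral pocket poorly. The cationic catalyst may also ionise the dienylic silyl ether. The fallback uses known chemistry and sets out from 14. The catalyst is omitted and the trienone is cyclised thermally in toluene at 25–50 °C, as is established for Z-diene decatrienones. Only the cis-fused adduct can form, but as the racemate, that is 15 together with the enantiomeric octenone F1. The enantiomers are separated by preparative chromatography on a chiral stationary phase (cellulose tris(3,5-dimethylphenylcarbamate)), and the route is rejoined at 15.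

Step 15. Ligand coupling at the hindered axial alkoxide may be slow, so that base-induced aryne formation from the iodonium salt, or transfer of the wrong aryl group, takes over. The fallback sets out from 21 and 17. Bromodestannylation of 21 with N-bromosuccinimide (MeCN, 0 °C) gives 2-bromo-5,5'-diallyl-2'-[(triisopropylsilyl)oxy]biphenyl F2. F2 is joined to alkoxide 23 by palladium-catalysed C–O cross-coupling (Pd2(dba)3, a di-tert-butyl(biaryl)phosphine, toluene, 80–100 °C), in which a tertiary alkoxide has no β-hydrogen to lose. The route is rejoined at 24.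

Step 10. Enolisation toward C5 with epimerisation of the ring fusion, or incomplete facial selectivity of the methyl transfer, may lower the stereochemical purity at C4 and C5. The fallback sets out from 16. Corey–Chaykovsky epoxidation with dimethylsulfoxonium methylide (Me3S(O)I, NaH, DMSO, rt) forms its betaine reversibly and so places the new carbon equatorial and the oxygen axial, giving the 4α,15-spiro-epoxide F3. Hydride opening at the CH2 terminus with LiEt3BH (THF, 0 °C) rejoins the route at 17.

**Further compounds**

F1 | step 8 | (4aS,7R,8aR)-4a-methyl-7-{2-[(triethylsilyl)oxy]propan-2-yl}-3,4,4a,7,8,8a-hexahydronaphthalen-1(2H)-one (enantiomer of 15) | O=C1CCC[C@@]2(C)C=C[C@H](C(C)(C)O[Si](CC)(CC)CC)C[C@H]21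
F2 | step 15 | 2-bromo-5,5'-diallyl-2'-[(triisopropylsilyl)oxy]biphenyl | C=CCc1ccc(Br)c(-c2cc(CC=C)ccc2O[Si](C(C)C)(C(C)C)C(C)C)c1
F3 | step 10 | 4α,15-spiro-epoxide of 16 (oxirane oxygen axial and α, CH2 equatorial and β; spiro carbon R) | O1C[C@]12CCC[C@]3(C)CC[C@@H](C(C)(C)O[Si](CC)(CC)CC)C[C@@H]32
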